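**Retrosynthetic overview**
1. Feature: in the oxolane ring O1–C2–C3–C4–C5, the aryl donor sits on C2, the carbonyl acceptor on C4, and C5 is a bare CH2 between C4 and O1. This is the 1,3-donor/acceptor imprint of an arylcyclopropane-1,1-dicarbonyl unit that has taken up CH2=O.
2. Late stage: the target comes from C4 epimerisation of the all-cis aryl ketone. The ketone comes from ArMgBr and a Weinreb amide, and the amide from opening a cis-fused furofuranone. The lactone C=O of that furofuranone is the future aroyl carbon and its lactone CH2O is the future C3 CH2OH.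
3. Key disconnection: O1–C2 and C4–C5, leading back to formaldehyde and an exo-6-aryl-2-oxo-3-oxabicyclo[3.1.0]hexane-1-carboxylate. Inversion at the aryl carbon turns the trans cyclopropane into the 2,3-cis oxolane.
4. The cyclopropane comes from an organocatalytic Michael-initiated ring closure of trimethoxycinnamaldehyde with dimethyl bromomalonate, followed by reduction and lactonisation.
5. Ring order: cyclopropane, then γ-lactone, then oxolane (the cyclopropane is consumed), and finally the lactone is opened.

Key step: step 3

Assumption: the facial sense of the diarylprolinol silyl ether is taken from the usual steric-shielding model of the s-trans E-iminium ion, in which the (S)-catalyst leads to the (2R,3S)-formylcyclopropane. The (R)-catalyst is therefore used for the (2S,3R) series; both enantiomers are commercial.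

Step 1
Reactants: 1 (E)-3-(3,4,5-trimethoxyphenyl)prop-2-enal; 2 dimethyl 2-bromomalonate
Product: 3 dimethyl (2S,3R)-2-formyl-3-(3,4,5-trimethoxyphenyl)cyclopropane-1,1-dicarboxylate
Conditions: (R)-2-[diphenyl(trimethylsilyloxy)methyl]pyrrolidine (20 mol %), 2,6-lutidine (1.1 equiv), CH2Cl2, 0 °C
Reagents that add atoms: none
Why: This is a Michael-initiated ring closure (iminium-activated conjugate addition of the bromomalonate, then 3-exo-tet alkylation of the enamine) in which the bulky pyrrolidine side chain blocks one face of the iminium ion and sets the aryl carbon as R, the closure places formyl trans to aryl, and the weak base only takes up HBr and should not open the product.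

Step 2
Reactants: 3 dimethyl (2S,3R)-2-formyl-3-(3,4,5-trimethoxyphenyl)cyclopropane-1,1-dicarboxylate
Product: 5 methyl (1R,5S,6R)-2-oxo-6-(3,4,5-trimethoxyphenyl)-3-oxabicyclo[3.1.0]hexane-1-carboxylate (aryl exo), via hydroxymethyl diester 4 (not isolated)
Conditions: NaBH4, MeOH, 0 °C; then PPTS (cat.), CH2Cl2, rt
Reagents that add atoms: none
Why: Chemoselective borohydride reduction of the aldehyde gives a primary alcohol that is necessarily cis to one of the geminal esters and closes the five-membered lactone by 5-exo-trig transesterification, which makes C1 stereogenic without touching C5 or C6.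

Step 3
Reactants: 5 methyl (1R,5S,6R)-2-oxo-6-(3,4,5-trimethoxyphenyl)-3-oxabicyclo[3.1.0]hexane-1-carboxylate; 6 formaldehyde (monomer)
Product: 7 methyl (3aS,4S,6aS)-1-oxo-4-(3,4,5-trimethoxyphenyl)tetrahydro-1H,3H-furo[3,4-c]furan-6a-carboxylate (cis-fused; angular ester; aryl cis to the lactone CH2)
Conditions: Sn(OTf)2 (10 mol %), CH2O (ca. 5 equiv, CH2Cl2 solution of monomer freshly cracked from dry paraformaldehyde), 4 Å MS, CH2Cl2, −40 → 0 °C, cold Et3N quench
Reagents that add atoms: none
Why: Proposed new method: Sn(OTf)2 held between the ester and lactone carbonyl oxygens of 5 polarises the bond from the quaternary carbon (future C4) to the aryl-bearing carbon (future C2), free formaldehyde displaces the incipient enolate from the rear of that benzylic carbon through its oxygen, and after rotation about the future C2–C3 bond the tin enolate carbon adds to the O1=C5H2 oxocarbenium carbon. The closest known reaction type is the Lewis-acid-catalysed (3+2) annulation of 2-arylcyclopropane-1,1-diesters (2,3-disubstituted ones included) with aryl, alkenyl and alkyl aldehydes, which runs with inversion at the donor carbon; formaldehyde as the aldehyde and a lactone-fused cyclopropane as its partner have not been shown, hence the label. The only ring closed is the oxolane, by an aldol-type attack in which the enolate C=C lies outside and the O1=C5 bond inside the forming ring (5-enolexo, formally 5-endo-trig), the same mode as in the parent annulation, where the cationic, strongly polarised acceptor makes it easy. C2 is fixed by the SN2-like inversion, which converts the trans aryl/CH2O relation of the cyclopropane into the 2,3-cis relation of the oxolane, and quaternary C4 is fixed by the lactone tether, because the arm that carries the oxocarbenium ion hangs from C3 and reaches only the enolate face leading to the cis-fused bicycle. Needed are cleavage of the aryl-substituted and not the ring-fusion cyclopropane bond, capture before free ionisation, and uptake of one formaldehyde only; the first follows from the aryl donor and from the better overlap of the external cyclopropane bond with the lactone carbonyl, the second from the low temperature and the modest cation-stabilising power of a 3,4,5-trimethoxyphenyl group (two inductively withdrawing meta methoxy groups, a twisted para one), the third from the fast intramolecular enolate capture. C3 is a spectator throughout, so any leakage through an open cation would surface as a separable 2,3-trans diastereomer and not as racemisation.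

Step 4
Reactants: 7 methyl (3aS,4S,6aS)-1-oxo-4-(3,4,5-trimethoxyphenyl)tetrahydro-1H,3H-furo[3,4-c]furan-6a-carboxylate
Product: 8 (3aS,4S,6aS)-4-(3,4,5-trimethoxyphenyl)tetrahydro-1H,3H-furo[3,4-c]furan-1-one (cis-fused)
Conditions: LiCl (3 equiv), H2O (3 equiv), DMSO, 140 °C
Reagents that add atoms: none
Why: In this Krapcho dealkoxycarbonylation chloride removes the methyl group of the doubly activated angular ester by SN2 attack, the carboxylate loses CO2 to give the lactone enolate, and protonation at C4 can only give the cis-fused bicyclo[3.3.0] skeleton, so hydrogen takes the place of the ester.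

Step 5
Reactants: 8 (3aS,4S,6aS)-4-(3,4,5-trimethoxyphenyl)tetrahydro-1H,3H-furo[3,4-c]furan-1-one
Product: 9 (3S,4S,5S)-4-(hydroxymethyl)-N-methoxy-N-methyl-5-(3,4,5-trimethoxyphenyl)oxolane-3-carboxamide (all-cis)
Conditions: MeNH(OMe)·HCl (3 equiv), AlMe3 (3 equiv), CH2Cl2, 0 °C → rt; aq potassium sodium tartrate
Reagents that add atoms: N,O-dimethylhydroxylamine hydrochloride, CNOC.Cl
Why: Aluminium-amide aminolysis of a γ-lactone (Weinreb amide formation) frees the C3 CH2OH group and turns the C4 carbonyl into a mono-addition acceptor while leaving all three stereocentres as they are.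

Step 6
Reactants: 9 (3S,4S,5S)-4-(hydroxymethyl)-N-methoxy-N-methyl-5-(3,4,5-trimethoxyphenyl)oxolane-3-carboxamide
Product: 10 (3S,4S,5S)-4-[(tert-butyldimethylsilyloxy)methyl]-N-methoxy-N-methyl-5-(3,4,5-trimethoxyphenyl)oxolane-3-carboxamide
Conditions: TBSCl, imidazole, CH2Cl2, 0 °C → rt (on crude 9)
Reagents that add atoms: tert-butyldimethylsilyl chloride, CC(C)(C)[Si](C)(C)Cl
Why: Routine silylation of the primary alcohol is carried out at once because the free γ-hydroxy amide (or its magnesium alkoxide) would relactonise and invite double aryl addition, and because a free cis γ-hydroxy ketone would be held as a bicyclic hemiketal and bias the later C4 equilibrium.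

Step 7
Reactants: 10 (3S,4S,5S)-4-[(tert-butyldimethylsilyloxy)methyl]-N-methoxy-N-methyl-5-(3,4,5-trimethoxyphenyl)oxolane-3-carboxamide; 11 5-bromo-1,2,3-trimethoxybenzene
Product: 13 [(3S,4S,5S)-4-[(tert-butyldimethylsilyloxy)methyl]-5-(3,4,5-trimethoxyphenyl)oxolan-3-yl](3,4,5-trimethoxyphenyl)methanone (all-cis), via arylmagnesium bromide 12 (not isolated)
Conditions: 11 (2 equiv), Mg turnings, THF, 40 °C; then 10, THF, 0 °C → rt; aq NH4Cl
Reagents that add atoms: magnesium, [Mg] (ends up in intermediate 12 only)
Why: Grignard addition to a Weinreb amide stops at the magnesium-chelated tetrahedral intermediate and releases the aryl ketone only on work-up, no stereocentre is formed, and any partial epimerisation at C4 runs in the wanted direction.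

Step 8
Reactants: 13 all-cis silyl ether ketone
Product: 14 [(3R,4S,5S)-4-[(tert-butyldimethylsilyloxy)methyl]-5-(3,4,5-trimethoxyphenyl)oxolan-3-yl](3,4,5-trimethoxyphenyl)methanone (aryl/CH2O cis, CH2O/aroyl trans)
Conditions: K2CO3 (0.5 equiv), MeOH–THF, rt
Reagents that add atoms: none
Why: Base-mediated epimerisation through the aryl ketone enolate under thermodynamic control should relax the crowded all-cis array to the isomer with the aroyl group trans to the C3 substituent (C4 from S to R), since C2 and C3 carry no acidic hydrogen and the ring C5–O1 bond lies nearly orthogonal to the enolate π system, which holds back β-elimination.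

Step 9
Reactants: 14 3,4-trans silyl ether ketone
Product: 15 [(3R,4S,5S)-4-(hydroxymethyl)-5-(3,4,5-trimethoxyphenyl)oxolan-3-yl](3,4,5-trimethoxyphenyl)methanone (CNP0148560.1)
Conditions: Bu4NF, AcOH (1:1), THF, 0 °C → rt
Reagents that add atoms: none
Why: Fluoride-mediated desilylation buffered with acetic acid should spare both the acid-labile benzylic C2–O1 bond and the base-sensitive C4 centre, and the trans hydroxy ketone cannot close to a hemiketal.

**Compound list**
1 | (E)-3-(3,4,5-trimethoxyphenyl)prop-2-enal | COc1cc(/C=C/C=O)cc(OC)c1OC | starting material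
2 | dimethyl 2-bromomalonate | COC(=O)C(Br)C(=O)OC | starting material
3 | dimethyl (2S,3R)-2-formyl-3-(3,4,5-trimethoxyphenyl)cyclopropane-1,1-dicarboxylate | COC(=O)C1(C(=O)OC)[C@@H](c2cc(OC)c(OC)c(OC)c2)[C@@H]1C=O | intermediate
4 | dimethyl (2S,3R)-2-(hydroxymethyl)-3-(3,4,5-trimethoxyphenyl)cyclopropane-1,1-dicarboxylate | COC(=O)C1(C(=O)OC)[C@@H](c2cc(OC)c(OC)c(OC)c2)[C@@H]1CO | intermediate
5 | methyl (1R,5S,6R)-2-oxo-6-(3,4,5-trimethoxyphenyl)-3-oxabicyclo[3.1.0]hexane-1-carboxylate | COC(=O)[C@@]12[C@@H](c3cc(OC)c(OC)c(OC)c3)[C@@H]1COC2=O | intermediate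
6 | formaldehyde (monomer, cracked from commercial paraformaldehyde) | C=O | starting material
7 | methyl (3aS,4S,6aS)-1-oxo-4-(3,4,5-trimethoxyphenyl)tetrahydro-1H,3H-furo[3,4-c]furan-6a-carboxylate | COC(=O)[C@@]12CO[C@H](c3cc(OC)c(OC)c(OC)c3)[C@@H]1COC2=O | intermediate
8 | (3aS,4S,6aS)-4-(3,4,5-trimethoxyphenyl)tetrahydro-1H,3H-furo[3,4-c]furan-1-one | O=C1OC[C@@H]2[C@H]1CO[C@@H]2c1cc(OC)c(OC)c(OC)c1 | intermediate
9 | (3S,4S,5S)-4-(hydroxymethyl)-N-methoxy-N-methyl-5-(3,4,5-trimethoxyphenyl)oxolane-3-carboxamide | CON(C)C(=O)[C@@H]1CO[C@H](c2cc(OC)c(OC)c(OC)c2)[C@@H]1CO | intermediate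
10 | (3S,4S,5S)-4-[(tert-butyldimethylsilyloxy)methyl]-N-methoxy-N-methyl-5-(3,4,5-trimethoxyphenyl)oxolane-3-carboxamide | CON(C)C(=O)[C@@H]1CO[C@H](c2cc(OC)c(OC)c(OC)c2)[C@@H]1CO[Si](C)(C)C(C)(C)C | intermediate
11 | 5-bromo-1,2,3-trimethoxybenzene | COc1cc(Br)cc(OC)c1OC | starting material
12 | (3,4,5-trimethoxyphenyl)magnesium bromide | COc1cc([Mg]Br)cc(OC)c1OC | intermediate
13 | [(3S,4S,5S)-4-[(tert-butyldimethylsilyloxy)methyl]-5-(3,4,5-trimethoxyphenyl)oxolan-3-yl](3,4,5-trimethoxyphenyl)methanone | COc1cc(C(=O)[C@@H]2CO[C@H](c3cc(OC)c(OC)c(OC)c3)[C@@H]2CO[Si](C)(C)C(C)(C)C)cc(OC)c1OC | intermediate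
14 | [(3R,4S,5S)-4-[(tert-butyldimethylsilyloxy)methyl]-5-(3,4,5-trimethoxyphenyl)oxolan-3-yl](3,4,5-trimethoxyphenyl)methanone | COc1cc(C(=O)[C@H]2CO[C@H](c3cc(OC)c(OC)c(OC)c3)[C@@H]2CO[Si](C)(C)C(C)(C)C)cc(OC)c1OC | intermediate
15 | [(3R,4S,5S)-4-(hydroxymethyl)-5-(3,4,5-trimethoxyphenyl)oxolan-3-yl](3,4,5-trimethoxyphenyl)methanone | COc1cc(C(=O)[C@H]2CO[C@H](c3cc(OC)c(OC)c(OC)c3)[C@@H]2CO)cc(OC)c1OC | target

**Step count:** 9 steps in total. The longest linear sequence is 9 steps (1 → 15); the aryl bromide 11 enters in the flask of step 7.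

**Steps most likely to fail**

Step 3 (labelled step). What may go wrong:
- Formaldehyde is a weak oxygen nucleophile and may polymerise on the Lewis acid faster than it attacks the benzylic carbon.
- Ionisation of the polarised cyclopropane bond ahead of capture would erode the inversion.
- Repeated formaldehyde insertion or hydroxymethylation of the electron-rich arene may compete.
- Re-ionisation of the C2–O1 bond of the product may move the aryl group to the convex face.

The fallback sets out from 3 and comes back at 7, and uses only the established substrate and aldehyde classes. Compound 3 is reduced with NaBH4 at −20 °C, and the alcohol 4 is silylated immediately (TBDPSCl, imidazole) before it lactonises. This gives dimethyl (2S,3R)-2-[(tert-butyldiphenylsilyloxy)methyl]-3-(3,4,5-trimethoxyphenyl)cyclopropane-1,1-dicarboxylate F1. A Sn(OTf)2- or AlCl3-catalysed (3+2) annulation with (E)-cinnamaldehyde follows; this aldehyde lies within proven scope and serves as a removable stand-in for formaldehyde. With the same inversion it should give dimethyl 4-[(tert-butyldiphenylsilyloxy)methyl]-2-[(E)-2-phenylethenyl]-5-(3,4,5-trimethoxyphenyl)oxolane-3,3-dicarboxylate (2,5-cis, 4,5-cis) F2. Ozonolysis (O3, CH2Cl2–MeOH, −78 °C; Me2S) cuts the styryl group down to the 2-formyl oxolane diester F3. Tsuji–Wilkinson decarbonylation with RhCl(PPh3)3 (1 equiv, toluene, reflux) then erases that carbon to leave dimethyl (4S,5S)-4-[(tert-butyldiphenylsilyloxy)methyl]-5-(3,4,5-trimethoxyphenyl)oxolane-3,3-dicarboxylate F4. Bu4NF frees the alcohol, which lactonises onto the cis ester and gives 7.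

Step 8. What may go wrong:
- β-Elimination of O1 from the enolate, which opens the ring to an α-methylene ketone, may compete with reprotonation.
- Slow proton return onto the crowded face may leave the equilibrium unreached.

The fallback sets out from 10 and comes back at 14. It moves the epimerisation to the much more acidic aldehyde level, where a tertiary amine is enough. i-Bu2AlH (THF, −78 °C) reduces 10 to the all-cis (3S,4S,5S)-4-[(tert-butyldimethylsilyloxy)methyl]-5-(3,4,5-trimethoxyphenyl)oxolane-3-carbaldehyde F5. Et3N or catalytic DBU in CH2Cl2 at rt equilibrates this to the 3,4-trans (3R,4S,5S)-carbaldehyde F6. Addition of 12 (THF, −78 °C) gives the diaryl carbinol F7 as a mixture at the carbinol carbon, which is of no consequence. Dess–Martin oxidation (NaHCO3, CH2Cl2) then gives 14.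

Step 4. What may go wrong at the temperature needed to demethylate a hindered quaternary ester:
- chloride attack on the lactone CH2,
- β-elimination from the lactone enolate,
- nucleophilic demethylation of the aryl ethers.

The fallback sets out from 7 and comes back at 8. It replaces nucleophilic dealkylation by hydrolysis and malonic-acid-type decarboxylation. LiOH (THF–H2O, rt to 40 °C) hydrolyses the ester and opens the lactone. Cold acidification with citric acid recloses the lactone to (3aS,4S,6aS)-1-oxo-4-(3,4,5-trimethoxyphenyl)tetrahydro-1H,3H-furo[3,4-c]furan-6a-carboxylic acid F8. Warming F8 in toluene (90–110 °C) should expel CO2 through the cyclic six-membered transition state, and tautomerisation gives cis-fused 8.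

**Further compounds**
F1 | step 3 | dimethyl (2S,3R)-2-[(tert-butyldiphenylsilyloxy)methyl]-3-(3,4,5-trimethoxyphenyl)cyclopropane-1,1-dicarboxylate | COC(=O)C1(C(=O)OC)[C@@H](c2cc(OC)c(OC)c(OC)c2)[C@@H]1CO[Si](c1ccccc1)(c1ccccc1)C(C)(C)C
F2 | step 3 | dimethyl 4-[(tert-butyldiphenylsilyloxy)methyl]-2-[(E)-2-phenylethenyl]-5-(3,4,5-trimethoxyphenyl)oxolane-3,3-dicarboxylate (2,5-cis, 4,5-cis) | COC(=O)C1(C(=O)OC)[C@H](/C=C/c2ccccc2)O[C@H](c2cc(OC)c(OC)c(OC)c2)[C@@H]1CO[Si](c1ccccc1)(c1ccccc1)C(C)(C)C
F3 | step 3 | dimethyl 4-[(tert-butyldiphenylsilyloxy)methyl]-2-formyl-5-(3,4,5-trimethoxyphenyl)oxolane-3,3-dicarboxylate (2,5-cis, 4,5-cis) | COC(=O)C1(C(=O)OC)[C@H](C=O)O[C@H](c2cc(OC)c(OC)c(OC)c2)[C@@H]1CO[Si](c1ccccc1)(c1ccccc1)C(C)(C)C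
F4 | step 3 | dimethyl (4S,5S)-4-[(tert-butyldiphenylsilyloxy)methyl]-5-(3,4,5-trimethoxyphenyl)oxolane-3,3-dicarboxylate | COC(=O)C1(C(=O)OC)CO[C@H](c2cc(OC)c(OC)c(OC)c2)[C@@H]1CO[Si](c1ccccc1)(c1ccccc1)C(C)(C)C
F5 | step 8 | (3S,4S,5S)-4-[(tert-butyldimethylsilyloxy)methyl]-5-(3,4,5-trimethoxyphenyl)oxolane-3-carbaldehyde (all-cis) | O=C[C@@H]1CO[C@H](c2cc(OC)c(OC)c(OC)c2)[C@@H]1CO[Si](C)(C)C(C)(C)C
F6 | step 8 | (3R,4S,5S)-4-[(tert-butyldimethylsilyloxy)methyl]-5-(3,4,5-trimethoxyphenyl)oxolane-3-carbaldehyde (3,4-trans) | O=C[C@H]1CO[C@H](c2cc(OC)c(OC)c(OC)c2)[C@@H]1CO[Si](C)(C)C(C)(C)C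
F7 | step 8 | [(3R,4S,5S)-4-[(tert-butyldimethylsilyloxy)methyl]-5-(3,4,5-trimethoxyphenyl)oxolan-3-yl](3,4,5-trimethoxyphenyl)methanol (both carbinol epimers) | COc1cc(C(O)[C@H]2CO[C@H](c3cc(OC)c(OC)c(OC)c3)[C@@H]2CO[Si](C)(C)C(C)(C)C)cc(OC)c1OC
F8 | step 4 | (3aS,4S,6aS)-1-oxo-4-(3,4,5-trimethoxyphenyl)tetrahydro-1H,3H-furo[3,4-c]furan-6a-carboxylic acid | OC(=O)[C@@]12CO[C@H](c3cc(OC)c(OC)c(OC)c3)[C@@H]1COC2=O
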